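Remark on the chemistry: unprimed locants belong to the tetrahydrochromone half (carbocycle ring C, pyranone ring D), primed locants to the aromatic chromone half (benzo ring A', pyranone ring B'). Cyclohexene intermediates keep shikimate locants; C1, C2, C3, C4, C5 and C6 of shikimate become C4a, C8a, C8, C7, C6 and C5. The target is (5S,6R,7S,8S), with O5/O6 trans, O6/O7 trans and O7/O8 cis. The atom mapping and configuration of the carbene precursor 25 and of the benzannulation product 28 were checked against the target and need no correction.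

## Structural features

The target is made of two 2-(2-phenylethyl)chromone units: an aromatic one (rings A' and B') carrying OMe on C7', and one whose carbocycle (ring C) is saturated and fused to pyranone ring D. The halves are joined by a secondary alkyl aryl ether from the stereogenic C8 to C6'. Ring C carries four contiguous oxygenated stereocentres C5 to C8, three of them as free hydroxyls. The triol is fragile: C5-O can ionise through the vinylogous donor O1, C8-H is vinylogously acidic (γ to the C4 carbonyl), and loss of water leads towards an aromatic ring. The real difficulty is the C8-O-C6' ether. C8 is hindered and flanked by an oxygenated carbon, and C6' sits on an electron-rich arene with no activation for nucleophilic substitution, while the configuration at C8 must survive. A second difficulty is to free the C8 hydroxyl alone among four hydroxyls. The key step exploits ring A': the ether oxygen on C6' is para to the ring oxygen on C8a' and ortho to the methoxy on C7'. This is the 4-alkoxyphenol pattern that a chromium carbene benzannulation builds around an oxygen already bound to C8.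

## Logic of the disconnections

36 to 35: three O-Si bonds are cut. The 5,6,7-triol is the most fragile part and is unveiled last, so all earlier chemistry runs on a protected, lipophilic substrate. The forward step must cleave three hindered contiguous silyl ethers without base (C8-H) and without strong acid (C5-O).

35 to 33 (through 34), then to 29 and 30: O1'-C2' of ring B' and C4'-C3' are cut. Ring B' is the cyclisation product of an o-hydroxyaryl ynone, and the ynone comes from an aldehyde and a terminal alkyne. This reduces the aromatic half to 29 and brings in the phenylethyl chain from 30. The addition must spare ring D and the acidic C8-H, the oxidation must spare the phenol, and the closure must be 6-endo.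

29 to 28: the formyl group is traced to its diethyl acetal. A free aldehyde would not survive the carbene chemistry, and the bulky acetal makes the alkyne substituent "large". The demand is a hydrolysis mild enough for silyl ethers.

28 to 25 and 26 (key disconnection): C5'-C6', C4a'-C8a' and C8'-C8a' are cut, and C8a' with its oxygen is traced to a carbonyl ligand. The ether oxygen is then attached to C8 before ring A' exists, so no substitution at C8 and no coupling to an unactivated arene is required. Ring A' collapses to a two-carbon enol ether unit on the carbene, one CO and a three-carbon alkyne. The forward step must insert the alkyne with the acetal-bearing carbon next to the CO-derived carbon and must give the phenol, not a five-membered ring.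

25 to 18 and 23 (through 24), and 23 to 19 and 20: the O-C(carbene) bond and the carbene C-Cr/C-C(O) bonds are cut. Alcoholysis of an acyloxycarbene forms the bond at the carbene carbon, so C8 is a spectator. The demand is that a hindered secondary alcohol with a single free hydroxyl attacks faster than the acyloxycarbene decomposes.

18 to 17, 15 and 14: only O-Si and acetal C-O bonds change. The cis-7,8-diol is the one pair that can share an isopropylidene group, which sets O7/O8 apart from O5/O6. Within the pair the C8 hydroxyl, next to the planar C8a, is the less hindered. The forward steps need a site-selective first silylation and an acetal hydrolysis that leaves silyl ethers.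

14 to 12: O1-C8a is cut and the C4a=C8a unsaturation is removed. C8a is the β-carbon of a cyclohexenyl ketone, the natural acceptor for the enol oxygen of a 1,3-diketone. The bicycle becomes a monocycle with an open side chain. The forward step must cyclise 6-endo and dehydrogenate faster than the C5 silyloxy group is eliminated.

12 to 9 and 10: C4-C3 is cut (Claisen-type acylation). All side-chain carbons of ring D come from 10. The demand is kinetic enolate regiocontrol and 1,2-attack on an unsaturated amide.

9 to 8 to 7: functional group changes only (amide from ester, O-Si bonds), which prepare the acyl donor and mask the new diol.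

7 to 5 (through 6): in shikimate locants the C6-O bond is cut and the C5-O bond is re-formed. The one oxygen that shikimate lacks sits on C6, trans to O5. A 5,6-alkene allows anti epoxidation and anti opening to deliver both. The demands are chemoselective, face-selective epoxidation and attack of water at the allylic carbon.

5 to 3 to 1: the C5=C6 alkene is traced to the C5 hydroxyl, and ester and acetal are removed. Compound 1 supplies all ring C carbons and the future C4. C3 and C4 of 1 are carried untouched into C8 and C7, and C5 is re-created under control of the acetal.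

## Other disconnections considered

Alternative 1: The C7-O and C8-O bonds of ring C are cut, which leads back to the flat 2-(2-phenylethyl)-4H-chromen-4-one A2. In the forward key step a naphthalene-dioxygenase-type enzyme in whole cells adds O2 across C7=C8 of A2 to give the cis-dihydrodiol A1.
- In its favour: C7 and C8 are set in one step from an achiral chromone, ring D is present from the start, and the remaining C5=C6 alkene invites the same anti epoxidation and anti opening that the chosen plan uses on the cyclohexene.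
- Against it: acceptance and site selectivity of such enzymes for A2 are open, since the phenyl ring of the side chain is itself a classical substrate and the 5,6-bond is a second site. The sense of induction is fixed by the enzyme. A1 can dehydrate to a phenol. Opening an epoxide at C5 of the bicycle has more cationic character (stabilised through O1) than opening at the cyclohexene stage, so the trans outcome is less secure.
- Comparison: on step count to ring C the alternative is better (about five steps against ten). On predictability of absolute and relative configuration the chosen chiral-pool plan is better. The two are equal on the main problem, because the C8 hydroxyl must still be set apart from C7-OH and joined to C6'.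

Alternative 2: C4a'-C5' and O1'-C2' are cut in one operation, which unfolds the aromatic half into the open-chain acetal triketone A4 attached to O8. In the forward key step BF3·OEt2 ionises the dimethyl acetal, the C4a' methylene attacks the oxocarbenium ion, loss of methanol and tautomerisation give the phenol, and its oxygen condenses with the C2' ketone to give A3.
- In its favour: both rings A' and B' form in one flask, no chromium is used, and A3 is identical with 35, so the endgame is the same single desilylation (equal).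
- Against it: A4 must already contain the ether from the hindered C8 oxygen to an sp3 carbon flanked by an acetal and an enol ether, a bond for which no reliable, retentive method is evident. The triketone can cyclise to a pyranone early or be O-alkylated by the oxocarbenium ion. BF3·OEt2 also threatens the silyl ethers and the ionisable C5-O bond.
- Comparison: the alternative is better in step economy after the ether is in place. The chosen plan is better where it matters most, because carbene alcoholysis makes the ether with certain retention at C8. Mechanistically the alternative relies on cationic aldol chemistry with several competing nucleophiles, the chosen plan on a metal-templated assembly with one main selectivity question.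

Alternative 3: O1-C8a is cut in a substrate that already carries the aryl ether, which leads to the shikimate-derived diketone A6, whose carboxyl carbon is C4. In the forward key step the diketone enol oxygen adds 6-endo-trig to C8a and Pd(OCOCF3)2 under O2 dehydrogenates the adduct to A5.
- In its favour: the aromatic chromone is made separately as the phenol A7 and joined to shikimate C3 by substitution, so the route is convergent and free of chromium. The ring D closure is the same reaction type as step 7 of the chosen route (equal), and it runs on a substrate without a β-silyloxy group on C5 (better).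
- Against it: A5 has no oxygen on C5. A late C-H oxidation would have to choose C5 over C8-H (also activated and oxygen-bearing) and over two benzylic methylene groups, and then give the 5,6-trans alcohol. Substitution at shikimate C3 with net retention needs a double inversion or a π-allyl process that competes with SN2' attack.
- Comparison: the alternative is shorter and more convergent up to the bicycle. The chosen plan is better on the C5 stereocentre, which it sets early by epoxide opening with a predictable anti course.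

Key step: step 13

## Route

Step 1
Reactants: 1 (-)-shikimic acid
Product: 3 methyl (3R,4S,5R)-5-hydroxy-3,4-(isopropylidenedioxy)cyclohex-1-ene-1-carboxylate, via methyl shikimate 2 (not isolated)
Conditions: MeOH, camphorsulfonic acid (cat.), reflux; concentrate; then Me2C(OMe)2, acetone, rt
Reagents that add atoms: methanol, CO; 2,2-dimethoxypropane, COC(C)(C)OC
Why: Fischer esterification followed by acid-catalysed transketalisation; only the cis-3,4-diol can close a dioxolane, so O5 stays free. No stereocentre is touched.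

Step 2
Reactants: 3
Product: 5 methyl (3R,4S)-3,4-(isopropylidenedioxy)cyclohexa-1,5-diene-1-carboxylate, via 5-O-triflate 4 (not isolated)
Conditions: Tf2O, pyridine, CH2Cl2, -20 °C; then DBU, 0 °C to rt
Reagents that add atoms: none
Why: Sulfonylation and E2 elimination; H4 is syn to the leaving group, so only an allylic H6 can be lost anti, which should give the conjugated diene. The acetal blocks aromatisation.

Step 3
Reactants: 5
Product: 7 methyl (3R,4S,5R,6S)-5,6-dihydroxy-3,4-(isopropylidenedioxy)cyclohex-1-ene-1-carboxylate, via 5,6-epoxide 6 (not isolated)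
Conditions: dimethyldioxirane, acetone, -20 to 0 °C; concentrate; then HClO4 (cat.), THF/H2O, 0 °C
Reagents that add atoms: dimethyldioxirane, CC1(C)OO1; water, O
Why: Electrophilic epoxidation should take the electron-richer C5=C6 and not the ester-bearing C1=C2, on the face opposite the dioxolane, which restores the natural C5 configuration. Acid-catalysed anti opening by water at the allylic C6 (inversion) then places O6 trans to O5 and cis to O3/O4.

Step 4
Reactants: 7
Product: 8 methyl (3R,4R,5S,6S)-5,6-bis(tert-butyldimethylsilyloxy)-3,4-(isopropylidenedioxy)cyclohex-1-ene-1-carboxylate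
Conditions: TBSOTf, 2,6-lutidine, CH2Cl2, 0 °C to rt
Reagents that add atoms: tert-butyldimethylsilyl trifluoromethanesulfonate, CC(C)(C)[Si](C)(C)OS(=O)(=O)C(F)(F)F
Why: A silyl triflate with a hindered base silylates both secondary hydroxyls of the trans-diol; no stereocentre is affected.

Step 5
Reactants: 8
Product: 9 (3R,4R,5S,6S)-5,6-bis(tert-butyldimethylsilyloxy)-N-methoxy-N-methyl-3,4-(isopropylidenedioxy)cyclohex-1-ene-1-carboxamide
Conditions: MeNH(OMe)·HCl, i-PrMgCl, THF, -20 to 0 °C
Reagents that add atoms: N,O-dimethylhydroxylamine hydrochloride, CNOC.Cl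
Why: Aminolysis of the ester by the chloromagnesium amide; the chelated adduct stops at the N-methoxy-N-methylamide, the acyl donor for step 6.

Step 6
Reactants: 9; 10 4-phenylbutan-2-one
Product: 12 1-[(3R,4R,5S,6S)-5,6-bis(tert-butyldimethylsilyloxy)-3,4-(isopropylidenedioxy)cyclohex-1-en-1-yl]-5-phenylpentane-1,3-dione, via lithium enolate of 4-phenylbutan-2-one 11 (not isolated)
Conditions: 10, LiN(i-Pr)2, THF, -78 °C; then 9, -78 to 0 °C; aq NH4Cl
Reagents that add atoms: none
Why: Kinetic deprotonation at the methyl group of 10 and Claisen-type C-acylation of the enolate by the N-methoxy-N-methylamide; excess enolate is used because the diketone is deprotonated as it forms. No stereocentre is involved.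

Step 7
Reactants: 12
Product: 14 (5S,6S,7R,8S)-5,6-bis(tert-butyldimethylsilyloxy)-7,8-(isopropylidenedioxy)-2-(2-phenylethyl)-5,6,7,8-tetrahydro-4H-chromen-4-one, via oxa-Michael adduct 13 (not isolated)
Conditions: Pd(OCOCF3)2 (20 mol %), DMSO, O2 (1 atm), 4 Å molecular sieves, 60 °C
Reagents that add atoms: none
Why: The diketone enol oxygen adds to the enone β-carbon (6-endo-trig oxa-Michael), and ketone 13 is then dehydrogenated by aerobic palladium catalysis (divalent palladium enolate at C4a, β-hydride elimination from C8a), the sequence known for turning 2'-hydroxychalcones and chromanones into chromones. The centres formed at C4a and C8a in 13 are erased again; C5 to C8 are not involved.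

Step 8
Reactants: 14
Product: 15 (5S,6S,7R,8S)-5,6-bis(tert-butyldimethylsilyloxy)-7,8-dihydroxy-2-(2-phenylethyl)-5,6,7,8-tetrahydro-4H-chromen-4-one
Conditions: CF3CO2H/H2O (9:1), CH2Cl2, 0 °C
Reagents that add atoms: none
Why: Aqueous acid hydrolysis of the cis-fused dioxolane; the protonated pyranone disfavours ionisation at C5 or C8, and hindered secondary silyl ethers should survive short exposure at 0 °C.

Step 9
Reactants: 15
Product: 17 (5S,6R,7S,8S)-5,6,7-tris(tert-butyldimethylsilyloxy)-2-(2-phenylethyl)-8-(triethylsilyloxy)-5,6,7,8-tetrahydro-4H-chromen-4-one, via 8-O-triethylsilyl 7-alcohol 16 (not isolated)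
Conditions: Et3SiCl, imidazole, CH2Cl2, -40 to -20 °C; then 2,6-lutidine, TBSOTf, 0 °C
Reagents that add atoms: chlorotriethylsilane, CC[Si](Cl)(CC)CC; tert-butyldimethylsilyl trifluoromethanesulfonate, CC(C)(C)[Si](C)(C)OS(=O)(=O)C(F)(F)F
Why: The C8 hydroxyl, next to the planar C8a, is less hindered than the C7 hydroxyl beside the C6 silyl ether and should take the triethylsilyl group first. The stronger silyl triflate then caps C7.

Step 10
Reactants: 17
Product: 18 (5S,6R,7R,8S)-5,6,7-tris(tert-butyldimethylsilyloxy)-8-hydroxy-2-(2-phenylethyl)-5,6,7,8-tetrahydro-4H-chromen-4-one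
Conditions: PPTS, MeOH/CH2Cl2, 0 °C to rt
Reagents that add atoms: none
Why: Acid-catalysed methanolysis removes the more labile triethylsilyl ether and leaves the three tert-butyldimethylsilyl ethers (standard selectivity between these groups).

Step 11
Reactants: 19 methoxyethene; 20 hexacarbonylchromium Cr(CO)6
Product: 23 tetramethylammonium pentacarbonyl(2-methoxy-1-oxidoprop-2-en-1-ylidene)chromate, via 1-methoxyvinyllithium 21 (not isolated), via lithium acylchromate 22 (not isolated)
Conditions: 19, t-BuLi, THF, -78 to 0 °C; Cr(CO)6, Et2O, 0 °C to rt; then Me4NBr, H2O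
Reagents that add atoms: tetramethylammonium bromide, C[N+](C)(C)C.[Br-]
Why: α-Lithiation of the enol ether, addition of the vinyllithium to a carbonyl ligand (Fischer synthesis of acylmetalates) and cation exchange to the storable ammonium salt.

Step 12
Reactants: 23; 18
Product: 25 pentacarbonyl{(1-methoxyethenyl){[(5S,6R,7R,8S)-5,6,7-tris(tert-butyldimethylsilyloxy)-4-oxo-2-(2-phenylethyl)-5,6,7,8-tetrahydro-4H-chromen-8-yl]oxy}methylidene}chromium, via acetoxycarbene complex 24 (not isolated)
Conditions: 23 (excess), CH3COBr, CH2Cl2, -40 °C; then 18, -40 to -10 °C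
Reagents that add atoms: none
Why: O-Acylation of the acylchromate gives the strongly electrophilic acetoxycarbene; the C8 hydroxyl adds to the carbene carbon and acetate leaves (addition-elimination, the standard entry to carbenes with chiral secondary alkoxy groups). The O-C8 bond is never broken, so C8 keeps its configuration; the cheap chromium salt is used in excess so that 18 is limiting.

Step 13
Reactants: 25; 26 3,3-diethoxyprop-1-yne
Product: 28 2-(diethoxymethyl)-5-methoxy-4-{[(5S,6R,7R,8S)-5,6,7-tris(tert-butyldimethylsilyloxy)-4-oxo-2-(2-phenylethyl)-5,6,7,8-tetrahydro-4H-chromen-8-yl]oxy}phenol, via tricarbonylchromium arene complex 27 (not isolated)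
Conditions: 26 (3 equiv), THF (degassed), 50 °C, argon; then air, MeCN, rt
Reagents that add atoms: none
Why: Thermal loss of one CO opens a site for the alkyne, which inserts into the Cr=C bond (C5'-C6'); CO insertion gives a chromium-bound dienylketene (C4a'-C8a'), whose 6π electrocyclisation closes ring A' (C8'-C8a'), and tautomerisation gives the phenol as its Cr(CO)3 complex, which air sets free. The closest known reaction type is the Dötz benzannulation of alkenyl(alkoxy)carbene chromium complexes with terminal alkynes, including carbenes with carbohydrate-derived alkoxy groups. The one ring formed, ring A', closes by electrocyclisation of the ketene; no stereocentre is created, and C8 is untouched because only the carbene carbon reacts. Regiochemistry is needed: the bulky acetal carbon must end next to the CO-derived carbon, which the steric preference at chromium for the small alkyne terminus beside the carbene carbon secures. Phenol formation must beat cyclopentannulation; an alkenyl alkoxy carbene on chromium in an ethereal solvent at moderate temperature favours CO insertion. The work-up uses air and no strong oxidant, so the hydroquinone monoether is not oxidised to a quinone with loss of the C8 alkoxy group.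

Step 14
Reactants: 28
Product: 29 2-hydroxy-4-methoxy-5-{[(5S,6R,7R,8S)-5,6,7-tris(tert-butyldimethylsilyloxy)-4-oxo-2-(2-phenylethyl)-5,6,7,8-tetrahydro-4H-chromen-8-yl]oxy}benzaldehyde
Conditions: PPTS, acetone/H2O, rt
Reagents that add atoms: water, O
Why: Mild acid hydrolysis of an electron-rich aryl acetal; silyl ethers survive, and the C8 aryl ether is stable because C8, attached to the electron-poor C8a, is a poor cation site.

Step 15
Reactants: 29; 30 4-phenylbut-1-yne
Product: 33 (5S,6R,7R,8S)-5,6,7-tris(tert-butyldimethylsilyloxy)-8-[4-hydroxy-5-(1-hydroxy-5-phenylpent-2-yn-1-yl)-2-methoxyphenoxy]-2-(2-phenylethyl)-5,6,7,8-tetrahydro-4H-chromen-4-one (both carbinol epimers), via lithium 4-phenylbut-1-ynide 31 (not isolated), via dichloro(4-phenylbut-1-ynyl)cerium 32 (not isolated)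
Conditions: 30 (4 equiv), n-BuLi, THF, -78 °C; CeCl3, -78 °C; then 29, -78 to -40 °C; aq NH4Cl
Reagents that add atoms: none
Why: One equivalent deprotonates the phenol; the weakly basic, oxophilic alkynylcerium then adds 1,2 to the aldehyde and should neither deprotonate C8-H nor attack a pyranone. The new carbinol centre is left uncontrolled because step 16 oxidises it.

Step 16
Reactants: 33
Product: 35 (5S,6R,7R,8S)-5,6,7-tris(tert-butyldimethylsilyloxy)-8-{[7-methoxy-4-oxo-2-(2-phenylethyl)-4H-chromen-6-yl]oxy}-2-(2-phenylethyl)-5,6,7,8-tetrahydro-4H-chromen-4-one, via ynone 34 (not isolated)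
Conditions: MnO2, CH2Cl2, rt; filter; then Et2NH, EtOH, rt to 40 °C
Reagents that add atoms: none
Why: MnO2 oxidises only the benzylic, propargylic carbinol. Diethylamine adds to the ynone to give an enaminone, which the phenol oxygen displaces in a 6-endo addition-elimination, so ring B' forms and the 5-exo aurone path is avoided.

Step 17
Reactants: 35
Product: 36 (5S,6R,7S,8S)-5,6,7-trihydroxy-8-{[7-methoxy-4-oxo-2-(2-phenylethyl)-4H-chromen-6-yl]oxy}-2-(2-phenylethyl)-5,6,7,8-tetrahydro-4H-chromen-4-one (CNP0125425.2)
Conditions: HF·pyridine, pyridine, THF, 0 °C to rt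
Reagents that add atoms: none
Why: Fluoride cleaves the three secondary silyl ethers; the pyridine-buffered, non-basic medium avoids deprotonation at C8 and ionisation at C5, so all four stereocentres are kept.

## Compound list

1 | (-)-shikimic acid, (3R,4S,5R)-3,4,5-trihydroxycyclohex-1-ene-1-carboxylic acid | O=C(O)C1=C[C@@H](O)[C@@H](O)[C@H](O)C1 | starting material
2 | methyl shikimate, methyl (3R,4S,5R)-3,4,5-trihydroxycyclohex-1-ene-1-carboxylate | COC(=O)C1=C[C@@H](O)[C@@H](O)[C@H](O)C1 | intermediate (not isolated)
3 | methyl (3R,4S,5R)-5-hydroxy-3,4-(isopropylidenedioxy)cyclohex-1-ene-1-carboxylate | COC(=O)C1=C[C@@H]2[C@@H](OC(C)(C)O2)[C@H](O)C1 | intermediate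
4 | methyl (3R,4R,5R)-3,4-(isopropylidenedioxy)-5-(trifluoromethylsulfonyloxy)cyclohex-1-ene-1-carboxylate | COC(=O)C1=C[C@@H]2[C@@H](OC(C)(C)O2)[C@H](OS(=O)(=O)C(F)(F)F)C1 | intermediate (not isolated)
5 | methyl (3R,4S)-3,4-(isopropylidenedioxy)cyclohexa-1,5-diene-1-carboxylate | COC(=O)C1=C[C@@H]2[C@@H](OC(C)(C)O2)C=C1 | intermediate
6 | methyl (3R,4R,5R,6R)-5,6-epoxy-3,4-(isopropylidenedioxy)cyclohex-1-ene-1-carboxylate (oxirane oxygen on the face opposite the dioxolane) | COC(=O)C1=C[C@@H]2[C@@H](OC(C)(C)O2)[C@H]3[C@@H]1O3 | intermediate (not isolated)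
7 | methyl (3R,4S,5R,6S)-5,6-dihydroxy-3,4-(isopropylidenedioxy)cyclohex-1-ene-1-carboxylate | COC(=O)C1=C[C@@H]2[C@@H](OC(C)(C)O2)[C@H](O)[C@H]1O | intermediate
8 | methyl (3R,4R,5S,6S)-5,6-bis(tert-butyldimethylsilyloxy)-3,4-(isopropylidenedioxy)cyclohex-1-ene-1-carboxylate | COC(=O)C1=C[C@@H]2[C@@H](OC(C)(C)O2)[C@H](O[Si](C)(C)C(C)(C)C)[C@H]1O[Si](C)(C)C(C)(C)C | intermediate
9 | (3R,4R,5S,6S)-5,6-bis(tert-butyldimethylsilyloxy)-N-methoxy-N-methyl-3,4-(isopropylidenedioxy)cyclohex-1-ene-1-carboxamide | CON(C)C(=O)C1=C[C@@H]2[C@@H](OC(C)(C)O2)[C@H](O[Si](C)(C)C(C)(C)C)[C@H]1O[Si](C)(C)C(C)(C)C | intermediate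
10 | 4-phenylbutan-2-one | CC(=O)CCc1ccccc1 | starting material
11 | lithium 4-phenylbut-1-en-2-olate | [Li]OC(=C)CCc1ccccc1 | intermediate (not isolated)
12 | 1-[(3R,4R,5S,6S)-5,6-bis(tert-butyldimethylsilyloxy)-3,4-(isopropylidenedioxy)cyclohex-1-en-1-yl]-5-phenylpentane-1,3-dione | O=C(CC(=O)CCc1ccccc1)C1=C[C@@H]2[C@@H](OC(C)(C)O2)[C@H](O[Si](C)(C)C(C)(C)C)[C@H]1O[Si](C)(C)C(C)(C)C | intermediate
13 | 5,6-bis(tert-butyldimethylsilyloxy)-7,8-(isopropylidenedioxy)-2-(2-phenylethyl)-4a,5,6,7,8,8a-hexahydro-4H-chromen-4-one (C5 to C8 configured as in 14; epimer mixture at C4a and C8a) | CC1(C)O[C@@H]2C3OC(CCc4ccccc4)=CC(=O)C3[C@H](O[Si](C)(C)C(C)(C)C)[C@@H](O[Si](C)(C)C(C)(C)C)[C@@H]2O1 | intermediate (not isolated)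
14 | (5S,6S,7R,8S)-5,6-bis(tert-butyldimethylsilyloxy)-7,8-(isopropylidenedioxy)-2-(2-phenylethyl)-5,6,7,8-tetrahydro-4H-chromen-4-one | CC1(C)O[C@@H]2c3oc(CCc4ccccc4)cc(=O)c3[C@H](O[Si](C)(C)C(C)(C)C)[C@@H](O[Si](C)(C)C(C)(C)C)[C@@H]2O1 | intermediate
15 | (5S,6S,7R,8S)-5,6-bis(tert-butyldimethylsilyloxy)-7,8-dihydroxy-2-(2-phenylethyl)-5,6,7,8-tetrahydro-4H-chromen-4-one | O[C@@H]1c2oc(CCc3ccccc3)cc(=O)c2[C@H](O[Si](C)(C)C(C)(C)C)[C@@H](O[Si](C)(C)C(C)(C)C)[C@@H]1O | intermediate
16 | (5S,6S,7S,8S)-5,6-bis(tert-butyldimethylsilyloxy)-7-hydroxy-2-(2-phenylethyl)-8-(triethylsilyloxy)-5,6,7,8-tetrahydro-4H-chromen-4-one | CC[Si](CC)(CC)O[C@@H]1c2oc(CCc3ccccc3)cc(=O)c2[C@H](O[Si](C)(C)C(C)(C)C)[C@@H](O[Si](C)(C)C(C)(C)C)[C@@H]1O | intermediate (not isolated)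
17 | (5S,6R,7S,8S)-5,6,7-tris(tert-butyldimethylsilyloxy)-2-(2-phenylethyl)-8-(triethylsilyloxy)-5,6,7,8-tetrahydro-4H-chromen-4-one | CC[Si](CC)(CC)O[C@@H]1c2oc(CCc3ccccc3)cc(=O)c2[C@H](O[Si](C)(C)C(C)(C)C)[C@@H](O[Si](C)(C)C(C)(C)C)[C@@H]1O[Si](C)(C)C(C)(C)C | intermediate
18 | (5S,6R,7R,8S)-5,6,7-tris(tert-butyldimethylsilyloxy)-8-hydroxy-2-(2-phenylethyl)-5,6,7,8-tetrahydro-4H-chromen-4-one | O[C@@H]1c2oc(CCc3ccccc3)cc(=O)c2[C@H](O[Si](C)(C)C(C)(C)C)[C@@H](O[Si](C)(C)C(C)(C)C)[C@@H]1O[Si](C)(C)C(C)(C)C | intermediate
19 | methoxyethene | COC=C | starting material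
20 | hexacarbonylchromium Cr(CO)6 | [Cr].[C-]#[O+].[C-]#[O+].[C-]#[O+].[C-]#[O+].[C-]#[O+].[C-]#[O+] | starting material
21 | 1-methoxyvinyllithium | [Li]C(=C)OC | intermediate (not isolated)
22 | lithium pentacarbonyl(2-methoxy-1-oxidoprop-2-en-1-ylidene)chromate | [Li+].C=C(OC)C([O-])=[Cr].[C-]#[O+].[C-]#[O+].[C-]#[O+].[C-]#[O+].[C-]#[O+] | intermediate (not isolated)
23 | tetramethylammonium pentacarbonyl(2-methoxy-1-oxidoprop-2-en-1-ylidene)chromate | C[N+](C)(C)C.C=C(OC)C([O-])=[Cr].[C-]#[O+].[C-]#[O+].[C-]#[O+].[C-]#[O+].[C-]#[O+] | intermediate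
24 | pentacarbonyl[acetoxy(1-methoxyethenyl)methylidene]chromium | C=C(OC)C(=[Cr])OC(C)=O.[C-]#[O+].[C-]#[O+].[C-]#[O+].[C-]#[O+].[C-]#[O+] | intermediate (not isolated)
25 | pentacarbonyl{(1-methoxyethenyl){[(5S,6R,7R,8S)-5,6,7-tris(tert-butyldimethylsilyloxy)-4-oxo-2-(2-phenylethyl)-5,6,7,8-tetrahydro-4H-chromen-8-yl]oxy}methylidene}chromium | C=C(OC)C(=[Cr])O[C@@H]1c2oc(CCc3ccccc3)cc(=O)c2[C@H](O[Si](C)(C)C(C)(C)C)[C@@H](O[Si](C)(C)C(C)(C)C)[C@@H]1O[Si](C)(C)C(C)(C)C.[C-]#[O+].[C-]#[O+].[C-]#[O+].[C-]#[O+].[C-]#[O+] | intermediate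
26 | 3,3-diethoxyprop-1-yne | C#CC(OCC)OCC | starting material
27 | tricarbonylchromium complex of 28 (Cr(CO)3 bound η6 to ring A') | CCOC(OCC)c1cc(O[C@@H]2c3oc(CCc4ccccc4)cc(=O)c3[C@H](O[Si](C)(C)C(C)(C)C)[C@@H](O[Si](C)(C)C(C)(C)C)[C@@H]2O[Si](C)(C)C(C)(C)C)c(OC)cc1O.[Cr].[C-]#[O+].[C-]#[O+].[C-]#[O+] | intermediate (not isolated)
28 | 2-(diethoxymethyl)-5-methoxy-4-{[(5S,6R,7R,8S)-5,6,7-tris(tert-butyldimethylsilyloxy)-4-oxo-2-(2-phenylethyl)-5,6,7,8-tetrahydro-4H-chromen-8-yl]oxy}phenol | CCOC(OCC)c1cc(O[C@@H]2c3oc(CCc4ccccc4)cc(=O)c3[C@H](O[Si](C)(C)C(C)(C)C)[C@@H](O[Si](C)(C)C(C)(C)C)[C@@H]2O[Si](C)(C)C(C)(C)C)c(OC)cc1O | intermediate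
29 | 2-hydroxy-4-methoxy-5-{[(5S,6R,7R,8S)-5,6,7-tris(tert-butyldimethylsilyloxy)-4-oxo-2-(2-phenylethyl)-5,6,7,8-tetrahydro-4H-chromen-8-yl]oxy}benzaldehyde | O=Cc1cc(O[C@@H]2c3oc(CCc4ccccc4)cc(=O)c3[C@H](O[Si](C)(C)C(C)(C)C)[C@@H](O[Si](C)(C)C(C)(C)C)[C@@H]2O[Si](C)(C)C(C)(C)C)c(OC)cc1O | intermediate
30 | 4-phenylbut-1-yne | C#CCCc1ccccc1 | starting material
31 | lithium 4-phenylbut-1-ynide | [Li]C#CCCc1ccccc1 | intermediate (not isolated)
32 | dichloro(4-phenylbut-1-ynyl)cerium | Cl[Ce](Cl)C#CCCc1ccccc1 | intermediate (not isolated)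
33 | (5S,6R,7R,8S)-5,6,7-tris(tert-butyldimethylsilyloxy)-8-[4-hydroxy-5-(1-hydroxy-5-phenylpent-2-yn-1-yl)-2-methoxyphenoxy]-2-(2-phenylethyl)-5,6,7,8-tetrahydro-4H-chromen-4-one (carbinol centre not controlled) | OC(C#CCCc1ccccc1)c1cc(O[C@@H]2c3oc(CCc4ccccc4)cc(=O)c3[C@H](O[Si](C)(C)C(C)(C)C)[C@@H](O[Si](C)(C)C(C)(C)C)[C@@H]2O[Si](C)(C)C(C)(C)C)c(OC)cc1O | intermediate
34 | (5S,6R,7R,8S)-5,6,7-tris(tert-butyldimethylsilyloxy)-8-[4-hydroxy-2-methoxy-5-(5-phenylpent-2-ynoyl)phenoxy]-2-(2-phenylethyl)-5,6,7,8-tetrahydro-4H-chromen-4-one | O=C(C#CCCc1ccccc1)c1cc(O[C@@H]2c3oc(CCc4ccccc4)cc(=O)c3[C@H](O[Si](C)(C)C(C)(C)C)[C@@H](O[Si](C)(C)C(C)(C)C)[C@@H]2O[Si](C)(C)C(C)(C)C)c(OC)cc1O | intermediate (not isolated)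
35 | (5S,6R,7R,8S)-5,6,7-tris(tert-butyldimethylsilyloxy)-8-{[7-methoxy-4-oxo-2-(2-phenylethyl)-4H-chromen-6-yl]oxy}-2-(2-phenylethyl)-5,6,7,8-tetrahydro-4H-chromen-4-one | COc1cc2oc(CCc3ccccc3)cc(=O)c2cc1O[C@@H]1c2oc(CCc3ccccc3)cc(=O)c2[C@H](O[Si](C)(C)C(C)(C)C)[C@@H](O[Si](C)(C)C(C)(C)C)[C@@H]1O[Si](C)(C)C(C)(C)C | intermediate
36 | (5S,6R,7S,8S)-5,6,7-trihydroxy-8-{[7-methoxy-4-oxo-2-(2-phenylethyl)-4H-chromen-6-yl]oxy}-2-(2-phenylethyl)-5,6,7,8-tetrahydro-4H-chromen-4-one | COc1cc2oc(CCc3ccccc3)cc(=O)c2cc1O[C@@H]1c2oc(CCc3ccccc3)cc(=O)c2[C@H](O)[C@@H](O)[C@@H]1O | target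

## Step count and least certain steps

Total: 17 steps. Longest linear sequence: 16 steps (steps 1 to 10 and 12 to 17, from 1 to 36); step 11 is a one-step side branch.

Step 13 (key step). The most likely failures are closure to a five-membered ring in place of CO insertion, alkyne insertion in the reverse sense, or thermal breakdown of the uncommon 1-methoxyethenyl carbene before the alkyne is taken up. All would stem from the extra donor on the alkenyl group and the bulk of the C8 alkoxy group. Fallback: starting from 18, the ether could be made by palladium-catalysed C-O cross-coupling of the secondary alcohol with the aryl bromide 6-bromo-7-methoxy-2-(2-phenylethyl)-4H-chromen-4-one F1 (Pd2(dba)3, tBuBrettPhos, Cs2CO3, toluene, 90 °C). F1 would be available from the corresponding commercial bromosalicylaldehyde by the chemistry of steps 15 and 16. The coupling forms O-C6' with retention at C8 and rejoins the route at 35.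

Step 12. Attack of the hindered C8 hydroxyl of 18 (beside the C7 silyl ether) on the acetoxycarbene may be slower than thermal decomposition of that acyloxycarbene. Fallback: starting from the less hindered diol 15, the same alcoholysis with 24 should take place at the more accessible C8 hydroxyl and give pentacarbonyl{[(5S,6S,7R,8S)-5,6-bis(tert-butyldimethylsilyloxy)-7-hydroxy-4-oxo-2-(2-phenylethyl)-5,6,7,8-tetrahydro-4H-chromen-8-yl]oxy(1-methoxyethenyl)methylidene}chromium F2. Silylation of its C7 hydroxyl (TBSOTf, 2,6-lutidine, CH2Cl2, -40 °C) returns to 25.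

Step 7. Adduct 13 has a silyloxy group β to its ketone, so β-elimination at C5, or β-hydride elimination towards C5 in place of C8a, may compete with the wanted dehydrogenation. Fallback: starting from 12, the adduct 13 would be isolated after acid-catalysed cyclisation (PPTS, CH2Cl2) and converted into its 4-trimethylsilyl dienol ether, the 4-silyloxy-2H-pyran F3 (Me3SiOTf, Et3N, CH2Cl2, -78 °C). Hydride abstraction from C8a with DDQ (CH2Cl2, 0 °C) then gives a silyloxypyrylium ion that collapses to 14, where the route is rejoined.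

Step 9. The first silylation may show poor site selectivity between the C8 and C7 hydroxyls, or the silyl group may migrate across the cis-diol. Fallback: starting from 15, MnO2 (CH2Cl2, rt) should oxidise only the allylic C8 carbinol to (5S,6S,7S)-5,6-bis(tert-butyldimethylsilyloxy)-7-hydroxy-2-(2-phenylethyl)-6,7-dihydro-5H-chromene-4,8-dione F4. Silylation (TBSOTf, 2,6-lutidine) gives (5S,6R,7S)-5,6,7-tris(tert-butyldimethylsilyloxy)-2-(2-phenylethyl)-6,7-dihydro-5H-chromene-4,8-dione F5. Luche reduction (NaBH4, CeCl3·7H2O, MeOH, -78 °C), with hydride entering anti to the C7 silyloxy group, should give the 7,8-cis alcohol 18, where the route is rejoined.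

Step 6. C-Acylation of a ketone enolate by the hindered, unsaturated amide 9 may be sluggish, which would allow enolate equilibration and self-condensation of 10. Fallback: starting from 9, addition of the lithium acetylide 31 (THF, -78 °C) gives the ynone 1-[(3R,4R,5S,6S)-5,6-bis(tert-butyldimethylsilyloxy)-3,4-(isopropylidenedioxy)cyclohex-1-en-1-yl]-5-phenylpent-2-yn-1-one F6. Conjugate addition of diethylamine (EtOH, rt) gives the enaminone 3-(diethylamino)-1-[(3R,4R,5S,6S)-5,6-bis(tert-butyldimethylsilyloxy)-3,4-(isopropylidenedioxy)cyclohex-1-en-1-yl]-5-phenylpent-2-en-1-one F7, and mild hydrolysis (aqueous acetic acid, THF, rt) gives 12, where the route is rejoined.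

## Further compounds

F1 | step 13 | 6-bromo-7-methoxy-2-(2-phenylethyl)-4H-chromen-4-one | COc1cc2oc(CCc3ccccc3)cc(=O)c2cc1Br
F2 | step 12 | pentacarbonyl{[(5S,6S,7R,8S)-5,6-bis(tert-butyldimethylsilyloxy)-7-hydroxy-4-oxo-2-(2-phenylethyl)-5,6,7,8-tetrahydro-4H-chromen-8-yl]oxy(1-methoxyethenyl)methylidene}chromium | C=C(OC)C(=[Cr])O[C@@H]1c2oc(CCc3ccccc3)cc(=O)c2[C@H](O[Si](C)(C)C(C)(C)C)[C@@H](O[Si](C)(C)C(C)(C)C)[C@@H]1O.[C-]#[O+].[C-]#[O+].[C-]#[O+].[C-]#[O+].[C-]#[O+]
F3 | step 7 | 4-trimethylsilyl dienol ether of 13, 5,6-bis(tert-butyldimethylsilyloxy)-7,8-(isopropylidenedioxy)-2-(2-phenylethyl)-4-(trimethylsilyloxy)-6,7,8,8a-tetrahydro-5H-chromene (C5 to C8 as in 14; C8a epimers) | CC1(C)O[C@@H]2C3OC(CCc4ccccc4)=CC(O[Si](C)(C)C)=C3[C@H](O[Si](C)(C)C(C)(C)C)[C@@H](O[Si](C)(C)C(C)(C)C)[C@@H]2O1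
F4 | step 9 | (5S,6S,7S)-5,6-bis(tert-butyldimethylsilyloxy)-7-hydroxy-2-(2-phenylethyl)-6,7-dihydro-5H-chromene-4,8-dione | O=C1c2oc(CCc3ccccc3)cc(=O)c2[C@H](O[Si](C)(C)C(C)(C)C)[C@@H](O[Si](C)(C)C(C)(C)C)[C@@H]1O
F5 | step 9 | (5S,6R,7S)-5,6,7-tris(tert-butyldimethylsilyloxy)-2-(2-phenylethyl)-6,7-dihydro-5H-chromene-4,8-dione | O=C1c2oc(CCc3ccccc3)cc(=O)c2[C@H](O[Si](C)(C)C(C)(C)C)[C@@H](O[Si](C)(C)C(C)(C)C)[C@@H]1O[Si](C)(C)C(C)(C)C
F6 | step 6 | 1-[(3R,4R,5S,6S)-5,6-bis(tert-butyldimethylsilyloxy)-3,4-(isopropylidenedioxy)cyclohex-1-en-1-yl]-5-phenylpent-2-yn-1-one | O=C(C#CCCc1ccccc1)C1=C[C@@H]2[C@@H](OC(C)(C)O2)[C@H](O[Si](C)(C)C(C)(C)C)[C@H]1O[Si](C)(C)C(C)(C)C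
F7 | step 6 | 3-(diethylamino)-1-[(3R,4R,5S,6S)-5,6-bis(tert-butyldimethylsilyloxy)-3,4-(isopropylidenedioxy)cyclohex-1-en-1-yl]-5-phenylpent-2-en-1-one (alkene geometry not controlled) | CCN(CC)C(CCc1ccccc1)=CC(=O)C1=C[C@@H]2[C@@H](OC(C)(C)O2)[C@H](O[Si](C)(C)C(C)(C)C)[C@H]1O[Si](C)(C)C(C)(C)C
A1 | alternative 1 | (7S,8S)-7,8-dihydroxy-2-(2-phenylethyl)-7,8-dihydro-4H-chromen-4-one | O[C@@H]1c2oc(CCc3ccccc3)cc(=O)c2C=C[C@@H]1O
A2 | alternative 1 | 2-(2-phenylethyl)-4H-chromen-4-one | O=c1cc(CCc2ccccc2)oc2ccccc12
A3 | alternative 2 | 5,6,7-tris-O-(tert-butyldimethylsilyl) derivative of 36 (identical with 35) | COc1cc2oc(CCc3ccccc3)cc(=O)c2cc1O[C@@H]1c2oc(CCc3ccccc3)cc(=O)c2[C@H](O[Si](C)(C)C(C)(C)C)[C@@H](O[Si](C)(C)C(C)(C)C)[C@@H]1O[Si](C)(C)C(C)(C)C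
A4 | alternative 2 | (5S,6R,7R,8S)-5,6,7-tris(tert-butyldimethylsilyloxy)-2-(2-phenylethyl)-8-[(1,1,3-trimethoxy-5,7,9-trioxo-11-phenylundec-3-en-2-yl)oxy]-5,6,7,8-tetrahydro-4H-chromen-4-one (side-chain centre and alkene geometry not defined) | COC(OC)C(O[C@@H]1c2oc(CCc3ccccc3)cc(=O)c2[C@H](O[Si](C)(C)C(C)(C)C)[C@@H](O[Si](C)(C)C(C)(C)C)[C@@H]1O[Si](C)(C)C(C)(C)C)C(OC)=CC(=O)CC(=O)CC(=O)CCc1ccccc1
A5 | alternative 3 | 5-deoxy-6,7-bis-O-(tert-butyldimethylsilyl) derivative of 36 | COc1cc2oc(CCc3ccccc3)cc(=O)c2cc1O[C@@H]1c2oc(CCc3ccccc3)cc(=O)c2C[C@@H](O[Si](C)(C)C(C)(C)C)[C@@H]1O[Si](C)(C)C(C)(C)C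
A6 | alternative 3 | 1-[4,5-bis(tert-butyldimethylsilyloxy)-3-{[7-methoxy-4-oxo-2-(2-phenylethyl)-4H-chromen-6-yl]oxy}cyclohex-1-en-1-yl]-5-phenylpentane-1,3-dione with the shikimate configuration (O3/O4 cis, O4/O5 trans) | O=C(CC(=O)CCc1ccccc1)C1=C[C@@H](Oc2cc3c(=O)cc(CCc4ccccc4)oc3cc2OC)[C@@H](O[Si](C)(C)C(C)(C)C)[C@H](O[Si](C)(C)C(C)(C)C)C1
A7 | alternative 3 | 6-hydroxy-7-methoxy-2-(2-phenylethyl)-4H-chromen-4-one | COc1cc2oc(CCc3ccccc3)cc(=O)c2cc1O
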